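**Plan**
- Cuts, in retrosynthetic order: the two benzyl-type C–O protections; the C7–H bond (C7 ketone); then C8a–C8 and C5–C6 together, which splits the carbocycle into 2-phenyl-1,3-dioxan-5-one (C6–C7–C8) and a 2-methoxy-4-oxopyran-3-carbaldehyde (C5, C4a, C8a); then the C3-formyl group, the O-methyl group and the ArCH2–CH2 bond.
- Enabling feature: C6–C7–C8 with cis O6/O8 is a dihydroxyacetone unit whose C7 ketone makes both flanking carbons nucleophilic. C5 (carbinol carbon on C4a) and C8a (the O1-bearing β-carbon of the pyranone ring) are 1,3-related electrophilic sites once C8a carries a methoxy leaving group.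
- Forward order: the side chain is joined to the pyranone ring first, the ring is set up as a γ-pyrone aldehyde, and the carbocycle is then closed onto it as a benzylidene-bridged bicycle (the acetal is a temporary ring). Acetal and benzyl ether are removed last.
- Stereochemistry: C6 from chiral lithium amide deprotonation plus axial aldol attack, C5 from the anti aldol, C8 forced cis to C6 by the acetal bridge, C7 from hydride addition to the bridged ketone on the dioxane face.

Key step: step 5

Assumption: by analogy with 4-substituted cyclohexanones, lithium bis[(R)-1-phenylethyl]amide is taken to remove the axial α-proton of 2-phenyl-1,3-dioxan-5-one that leads to the (S)-enolate; if the opposite sense is found, the (S,S)-amide is used.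

Ar = 3-(benzyloxy)-4-methoxyphenyl. Bicyclic compounds use the chromone numbering of the target.

Step 1
Reactants: 1 3-(benzyloxy)-4-methoxybenzyl alcohol
Product: 2 3-(benzyloxy)-4-methoxybenzyl bromide
Conditions: PBr3, CH2Cl2, 0 °C
Reagents that add atoms: phosphorus tribromide, BrP(Br)Br
Why: Bromide displaces the activated benzylic phosphite ester (alcohol-to-bromide conversion with PBr3), which should be clean for an electron-rich benzylic alcohol at 0 °C.

Step 2
Reactants: 3 4-hydroxy-6-methyl-2H-pyran-2-one; 2 3-(benzyloxy)-4-methoxybenzyl bromide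
Product: 5 6-(2-Ar-ethyl)-4-hydroxy-2H-pyran-2-one, via dianion 4 (not isolated)
Conditions: LiN(i-Pr)2 (2.2 equiv), THF, −78 → 0 °C; then 2, −78 °C → rt; HCl (aq)
Reagents that add atoms: none
Why: In the dianion the C6-methyl carbanion is the most nucleophilic site, so benzylation should occur there only (dianion alkylation of triacetic acid lactone).

Step 3
Reactants: 5 6-(2-Ar-ethyl)-4-hydroxy-2H-pyran-2-one
Product: 6 6-(2-Ar-ethyl)-2-methoxy-4H-pyran-4-one
Conditions: CF3SO3CH3 (1.2 equiv), CH2Cl2, rt; NaHCO3 (aq) work-up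
Reagents that add atoms: methyl trifluoromethanesulfonate, COS(=O)(=O)C(F)(F)F
Why: The hard methylating agent should alkylate the neutral pyranone at the lactone carbonyl oxygen and loss of the 4-OH proton then gives the 2-methoxy-4-pyranone (known regioselective O-methylation of 4-hydroxy-2-pyranones to α-methoxy-γ-pyrones).

Step 4
Reactants: 6 6-(2-Ar-ethyl)-2-methoxy-4H-pyran-4-one
Product: 8 6-(2-Ar-ethyl)-2-methoxy-4-oxo-4H-pyran-3-carbaldehyde, via iminium salt 7 (not isolated)
Conditions: POCl3 (1.2 equiv), DMF, 0 → 40 °C; NaOAc (aq)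
Reagents that add atoms: N,N-dimethylformamide, CN(C)C=O (formyl carbon); water, O (formyl oxygen)
Why: C3 is the β-carbon of the O1–C2(OMe) ketene-acetal unit and therefore the most nucleophilic carbon, so the chloroiminium ion should attack there and hydrolysis of 7 gives the aldehyde (Vilsmeier–Haack formylation).

Step 5
Reactants: 9 2-phenyl-1,3-dioxan-5-one; 8 6-(2-Ar-ethyl)-2-methoxy-4-oxo-4H-pyran-3-carbaldehyde
Product: 14 (5S,6S,8R)-2-(2-Ar-ethyl)-6,8-O-[(R)-benzylidene]-6,8-dihydroxy-5-(triethylsilyloxy)-5,6-dihydro-4H-chromene-4,7(8H)-dione, via dioxinolate 10 (not isolated), via aldolate 11 (not isolated), via silyl ether 12 (not isolated), via silyloxy enolate 13 (not isolated)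
Conditions: bis[(R)-1-phenylethyl]amine hydrochloride (1.1 equiv), n-BuLi (2.2 equiv), THF, −78 → 0 → −78 °C; 9, −78 °C; 8, −78 °C; Et3SiOSO2CF3 (1.1 equiv), −78 °C; LiN(SiMe3)2 (1.3 equiv), −78 → −20 °C; NH4Cl (aq)
Reagents that add atoms: triethylsilyl trifluoromethanesulfonate, CC[Si](CC)(CC)OS(=O)(=O)C(F)(F)F
Why: Proposed new method: enantioselective deprotonation of 9 gives enolate 10, which adds to the aldehyde of 8 through a Zimmerman–Traxler chair (C5–C6 bond); the aldolate 11 is silylated to 12 so that it cannot cleave by retro-aldol, and kinetic deprotonation at the remaining α-CH2 gives enolate 13, whose carbon (C8) adds to C8a of the 2-methoxypyranone and expels methoxide (C8–C8a bond, a vinylogous acyl substitution). The closest known reaction types are the chiral-lithium-amide aldol of 1,3-dioxan-5-ones, the α,α'-annulation of dioxanone enamines with 1,3-bis-electrophiles to 2,4-dioxabicyclo[3.3.1]nonan-9-ones, and the [3+3] annulation of 1,3-dinucleophiles with 3-formylchromones. The carbocycle closes in the second bond formation by a 6-(enolendo)-endo-trig addition–elimination, which is possible only when the C6 substituent is axial on the dioxanone chair. C6 is controlled by the chiral amide (which α-proton is removed) together with axial attack trans to the equatorial phenyl group, C5 by the anti-selective chair transition state of the ring (E)-enolate, C8 by the bridge, which can only form cis to C6, and the acetal carbon becomes stereogenic with phenyl exo. The step needs the aldehyde to react before C8a and C-attack to win over O-attack: the hard lithium enolate should add 1,2 to the aldehyde at −78 °C while C8a, with two oxygen donors, stays inert until the intramolecular stage, and O-attack at C8a is reversible whereas C-attack ends irreversibly with loss of methoxide. The acetal bridge also forbids dehydration of the ketol, because the alkene would sit at a bridgehead.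

Step 6
Reactants: 14 bridged ketone (5-O-triethylsilyl, 6,8-O-benzylidene)
Product: 16 (5S,6S,7R,8S)-2-(2-Ar-ethyl)-6,8-O-[(R)-benzylidene]-5,6,7,8-tetrahydroxy-5,6,7,8-tetrahydro-4H-chromen-4-one, via silyl ether alcohol 15 (not isolated)
Conditions: NaBH4, MeOH/THF, −78 °C; then Bu4NF, AcOH, THF, 0 °C → rt
Reagents that add atoms: none
Why: Hydride should add to the C7 carbonyl of the bridged 1,3-dioxan-5-one along the axial trajectory of the dioxane chair, flanked only by the lone pairs of O6 and O8 (the other face is screened by the pyranone ring and the axial C5–H), which places the C7 hydroxyl trans to O6 and O8, and fluoride then cleaves the silyl ether (substrate-controlled ketone reduction followed by desilylation).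

Step 7
Reactants: 16 6,8-O-benzylidene tetrol benzyl ether
Product: 17 (5S,6S,7R,8S)-5,6,7,8-tetrahydroxy-2-[2-(3-hydroxy-4-methoxyphenyl)ethyl]-5,6,7,8-tetrahydro-4H-chromen-4-one (CNP0224308.1)
Conditions: H2 (1 atm), 10% Pd/C, EtOAc/MeOH, rt
Reagents that add atoms: none
Why: Hydrogenolysis should cleave the benzylidene acetal and the aryl benzyl ether in one neutral operation, under which the pyranone double bonds are not reduced and the tetrol is not exposed to acid that could dehydrate it.

**Compound list**
1 | 3-(benzyloxy)-4-methoxybenzyl alcohol | COc1ccc(CO)cc1OCc1ccccc1 | starting material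
2 | 3-(benzyloxy)-4-methoxybenzyl bromide | COc1ccc(CBr)cc1OCc1ccccc1 | intermediate
3 | 4-hydroxy-6-methyl-2H-pyran-2-one | Cc1cc(O)cc(=O)o1 | starting material
4 | dilithium dianion of 3 (4-oxide, 6-methylide) | [Li+].[Li+].[CH2-]c1cc([O-])cc(=O)o1 | intermediate
5 | 6-[2-(3-benzyloxy-4-methoxyphenyl)ethyl]-4-hydroxy-2H-pyran-2-one | O=c1cc(O)cc(CCc2ccc(OC)c(OCc3ccccc3)c2)o1 | intermediate
6 | 6-[2-(3-benzyloxy-4-methoxyphenyl)ethyl]-2-methoxy-4H-pyran-4-one | COc1cc(=O)cc(CCc2ccc(OC)c(OCc3ccccc3)c2)o1 | intermediate
7 | N-{[6-(2-Ar-ethyl)-2-methoxy-4-oxo-4H-pyran-3-yl]methylidene}-N-methylmethanaminium chloride | C[N+](C)=Cc1c(OC)oc(CCc2ccc(OC)c(OCc3ccccc3)c2)cc1=O.[Cl-] | intermediate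
8 | 6-[2-(3-benzyloxy-4-methoxyphenyl)ethyl]-2-methoxy-4-oxo-4H-pyran-3-carbaldehyde | COc1oc(CCc2ccc(OC)c(OCc3ccccc3)c2)cc(=O)c1C=O | intermediate
9 | 2-phenyl-1,3-dioxan-5-one | O=C1COC(c2ccccc2)OC1 | starting material
10 | lithium (S)-2-phenyl-4H-1,3-dioxin-5-olate | [Li+].[O-]C1=CO[C@@H](c2ccccc2)OC1 | intermediate
11 | lithium (S)-[6-(2-Ar-ethyl)-2-methoxy-4-oxo-4H-pyran-3-yl][(2S,4S)-5-oxo-2-phenyl-1,3-dioxan-4-yl]methanolate (anti aldolate, side chain trans to phenyl) | COc1oc(CCc2ccc(OC)c(OCc3ccccc3)c2)cc(=O)c1[C@H]([O-])[C@@H]1O[C@@H](c2ccccc2)OCC1=O.[Li+] | intermediate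
12 | (2S,4S)-4-{(S)-[6-(2-Ar-ethyl)-2-methoxy-4-oxo-4H-pyran-3-yl](triethylsilyloxy)methyl}-2-phenyl-1,3-dioxan-5-one | COc1oc(CCc2ccc(OC)c(OCc3ccccc3)c2)cc(=O)c1[C@H](O[Si](CC)(CC)CC)[C@@H]1O[C@@H](c2ccccc2)OCC1=O | intermediate
13 | lithium (2S,4S)-4-{(S)-[6-(2-Ar-ethyl)-2-methoxy-4-oxo-4H-pyran-3-yl](triethylsilyloxy)methyl}-2-phenyl-4H-1,3-dioxin-5-olate | COc1oc(CCc2ccc(OC)c(OCc3ccccc3)c2)cc(=O)c1[C@H](O[Si](CC)(CC)CC)[C@@H]1O[C@@H](c2ccccc2)OC=C1[O-].[Li+] | intermediate
14 | (5S,6S,8R)-2-(2-Ar-ethyl)-6,8-O-[(R)-benzylidene]-6,8-dihydroxy-5-(triethylsilyloxy)-5,6-dihydro-4H-chromene-4,7(8H)-dione (phenyl exo; C5, C6, C8 arranged as in the target) | COc1ccc(CCc2cc(=O)c3c(o2)[C@H]4O[C@H](c5ccccc5)O[C@H](C4=O)[C@H]3O[Si](CC)(CC)CC)cc1OCc1ccccc1 | intermediate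
15 | (5S,6R,7R,8S)-2-(2-Ar-ethyl)-6,8-O-[(R)-benzylidene]-6,7,8-trihydroxy-5-(triethylsilyloxy)-5,6,7,8-tetrahydro-4H-chromen-4-one (C7–OH trans to O6 and O8) | COc1ccc(CCc2cc(=O)c3c(o2)[C@H]4O[C@H](c5ccccc5)O[C@H]([C@H]4O)[C@H]3O[Si](CC)(CC)CC)cc1OCc1ccccc1 | intermediate
16 | (5S,6S,7R,8S)-2-(2-Ar-ethyl)-6,8-O-[(R)-benzylidene]-5,6,7,8-tetrahydroxy-5,6,7,8-tetrahydro-4H-chromen-4-one | COc1ccc(CCc2cc(=O)c3c(o2)[C@H]4O[C@H](c5ccccc5)O[C@H]([C@H]4O)[C@H]3O)cc1OCc1ccccc1 | intermediate
17 | (5S,6S,7R,8S)-5,6,7,8-tetrahydroxy-2-[2-(3-hydroxy-4-methoxyphenyl)ethyl]-5,6,7,8-tetrahydro-4H-chromen-4-one | COc1ccc(CCc2cc(=O)c3c(o2)[C@@H](O)[C@H](O)[C@@H](O)[C@H]3O)cc1O | target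

**Count**
Total steps: 7. Longest linear sequence: 7 (1 → 2 → 5 → 6 → 8 → 14 → 16 → 17).

**Steps most likely to fail**

Step 5 (bears the label "Proposed new method:"). What may go wrong: retro-aldol cleavage or β-elimination during the second enolization, ring closure through the enolate oxygen instead of carbon, and incomplete enantiotopic selection in the deprotonation. Fallback: it sets out from 8 and 9 and comes back at 14. The asymmetric lithium aldol and the silylation are stopped after the silyl ether 12, which is isolated and, if needed, enriched by crystallization (chiral-lithium-amide aldol of dioxanones, known). 12 is then converted with LiN(i-Pr)2 and Me3SiCl at −78 °C into the kinetic trimethylsilyl enol ether F1. F1 is closed with Me3SiOSO2CF3 in CH2Cl2 at −78 °C: the pyranone is turned into a 4-silyloxy-2-methoxypyrylium ion, the enol silane attacks it at C8a (Mukaiyama-type addition of enol silanes to silyloxypyrylium triflates, known), and loss of methoxytrimethylsilane gives 14. The ring is thus closed by a cationic instead of an anionic addition–elimination and without free alkoxide or methoxide.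

Step 4. What may go wrong: formylation at C5 of the pyranone instead of C3, or exchange or loss of the 2-methoxy group under the chlorinating conditions. Fallback: it sets out from 6 and comes back at 8. Bromination with N-bromosuccinimide in MeCN at 0 °C should take place at the same most nucleophilic carbon and give the 3-bromopyranone F2. Bromine–magnesium exchange with i-PrMgCl·LiCl in THF at −40 °C, followed by DMF in the same flask, then gives 8 (halogenation, exchange and formylation instead of direct electrophilic formylation).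

Step 6. What may go wrong: hydride delivery from the pyranone face (poor facial selectivity at C7), or ring opening by retro-aldol if the silyl group is lost before reduction. Fallback: it sets out from 14 and comes back at 17. Bu4NF/AcOH removes the silyl group to give the bridged ketol F3. Hydrogenolysis (H2, Pd/C) removes acetal and benzyl ether to give the monocyclic keto-triol F4. Me4NBH(OAc)3 in MeCN/AcOH at −30 °C then reduces the C7 ketone by intramolecular delivery from the boron-bound C5, C6 and C8 hydroxyls, which all lie on one face, so the new C7 hydroxyl is placed trans to them (hydroxyl-directed reduction of hydroxy ketones, known), giving 17 directly.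

Further compounds
F1 | step 5 | (2S,4S)-4-{(S)-[6-(2-Ar-ethyl)-2-methoxy-4-oxo-4H-pyran-3-yl](triethylsilyloxy)methyl}-2-phenyl-5-(trimethylsilyloxy)-4H-1,3-dioxine | COc1oc(CCc2ccc(OC)c(OCc3ccccc3)c2)cc(=O)c1[C@H](O[Si](CC)(CC)CC)[C@@H]1O[C@@H](c2ccccc2)OC=C1O[Si](C)(C)C
F2 | step 4 | 6-[2-(3-benzyloxy-4-methoxyphenyl)ethyl]-3-bromo-2-methoxy-4H-pyran-4-one | COc1oc(CCc2ccc(OC)c(OCc3ccccc3)c2)cc(=O)c1Br
F3 | step 6 | (5S,6S,8R)-2-(2-Ar-ethyl)-6,8-O-[(R)-benzylidene]-5,6,8-trihydroxy-5,6-dihydro-4H-chromene-4,7(8H)-dione | COc1ccc(CCc2cc(=O)c3c(o2)[C@H]4O[C@H](c5ccccc5)O[C@H](C4=O)[C@H]3O)cc1OCc1ccccc1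
F4 | step 6 | (5S,6S,8R)-5,6,8-trihydroxy-2-[2-(3-hydroxy-4-methoxyphenyl)ethyl]-5,6-dihydro-4H-chromene-4,7(8H)-dione | COc1ccc(CCc2cc(=O)c3c(o2)[C@@H](O)C(=O)[C@@H](O)[C@H]3O)cc1O
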